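Assumption: natural (+)-(3S,6E)-nerolidol of high ee (from cabreuva oil) and (2E,6E)-farnesyl acetate are treated as commercial.

**Retrosynthetic overview** (ring numbering: C1 = CH stereocentre, C2 = allylic CH2, C3=C4, C7=C8, C11=C12, C13, C14; C15 = carbinol)
- C15 + C15 split. (3S,6E)-Nerolidol (1) supplies the side chain, the C15 carbinol stereocentre, C1 and C14. (2E,6E)-Farnesyl acetate (2) supplies C2–C13 with all three E-olefins already in place.
- C1–H is set last, by OH-directed hydrogenation of a C1=C14 ring olefin (1,2-induction from the purchased C15 centre).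
- The only ring (14-membered) is closed at C1–C2 by a Ni-electrocatalytic alkenyl triflate/allylic acetate coupling, which is the key step.
- C13–C14 comes from alkylating the methyl-ketone enolate (Wacker product of 1) with 12-bromofarnesyl acetate.

**Step 1**
Reactants: 1, (3S,6E)-nerolidol
Product: 3, (3S,6E)-3-hydroxy-3,7,11-trimethyldodeca-6,10-dien-2-one
Conditions: PdCl2 (10 mol %), CuCl (1 equiv), O2 (1 atm), DMF/H2O 7:1, rt
Reagents that add atoms: water, O
Why: Tsuji–Wacker oxidation converts only the monosubstituted vinyl group into the methyl ketone, because trisubstituted olefins bind Pd(II) too weakly, and the quaternary carbinol centre is not touched.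

**Step 2**
Reactants: 2, (2E,6E)-farnesyl acetate
Product: 4, (2E,6E,10E)-12-hydroxy-3,7,11-trimethyldodeca-2,6,10-trien-1-yl acetate
Conditions: SeO2 (0.3 equiv), t-BuOOH, salicylic acid (cat.), CH2Cl2, 0 °C to rt; then NaBH4, MeOH, 0 °C
Reagents that add atoms: selenium dioxide, O=[Se]=O; tert-butyl hydroperoxide, CC(C)(C)OO
Why: Sharpless–Umbreit allylic oxidation (ene/[2,3] sequence) selectively hydroxylates the E-methyl of the terminal, most electron-rich olefin, and the borohydride work-up returns any over-oxidised enal.

**Step 3**
Reactants: 4
Product: 5, (2E,6E,10E)-12-bromo-3,7,11-trimethyldodeca-2,6,10-trien-1-yl acetate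
Conditions: CBr4, PPh3, CH2Cl2, 0 °C
Reagents that add atoms: carbon tetrabromide, BrC(Br)(Br)Br
Why: The Appel reaction converts the primary allylic alcohol into the bromide under neutral conditions, without allylic transposition or loss of the acetate.

**Step 4**
Reactants: 3 (1.2 equiv) and 5
Product: 6, (2E,6E,10E,15S,18E)-15-hydroxy-3,7,11,15,19,23-hexamethyl-14-oxotetracosa-2,6,10,18,22-pentaen-1-yl acetate
Conditions: LDA (2.5 equiv), THF, −78 °C; DMPU, then 5, −78 to −30 °C
Reagents that add atoms: none
Why: In this acyloin-dianion α′-alkylation the ketone can enolise only toward CH3, so SN2 attack on the primary allylic bromide forms C13–C14 regiospecifically and faster than attack on the acetate at low temperature.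

**Step 5**
Reactants: 6
Product: 7, (2E,6E,10E,13Z,15S,18E)-15-hydroxy-3,7,11,15,19,23-hexamethyl-14-(trifluoromethylsulfonyloxy)tetracosa-2,6,10,13,18,22-hexaen-1-yl acetate
Conditions: KHMDS (2.05 equiv), THF, −78 °C; Comins' reagent (1.1 equiv), −78 to −40 °C
Reagents that add atoms: Comins' reagent, FC(F)(F)S(=O)(=O)N(c1ccc(Cl)cn1)S(=O)(=O)C(F)(F)F
Why: In this Comins enol triflation the bulky tertiary acyl substituent enforces the Z(O)-enolate (OTf cis to C12, carbinol cis to H), the ketone CH2 is more acidic than the acetate, and the hindered tertiary alkoxide is not sulfonylated.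

**Step 6 (key step)**
Reactants: 7
Product: 8, (2S,5E)-6,10-dimethyl-2-[(1E,4E,8E,12E)-4,8,12-trimethylcyclotetradeca-1,4,8,12-tetraen-1-yl]undeca-5,9-dien-2-ol
Conditions: NiBr2·dme (20 mol %), dtbbpy (24 mol %), NaI (0.5 equiv), n-Bu4NPF6, DMA, undivided cell, Zn(+)/Ni foam(−), 4 mA, about 2.5 F/mol, 7 added by syringe pump over 12 h (final 2 mM), 25 °C
Reagents that add atoms: none
Why: Proposed new method: a macrocyclising Ni-electrocatalytic cross-electrophile coupling of an alkenyl triflate with an allylic acetate, in which cathodically generated (dtbbpy)Ni(0) inserts into C(sp2)–OTf, one-electron reduction gives an alkenyl–Ni(I) that ionises the tethered allylic acetate to an alkenyl(η3-allyl)Ni(III), and reductive elimination at the unhindered CH2 terminus (syn π-allyl, so the adjacent E-olefin is kept and the 14- rather than 12-membered ring forms) makes C1–C2 as a skipped diene with no free alkyl radical that could cyclise onto the polyene, while current and feed rate hold Ni(0) and substrate at pseudo-high dilution; the closest known reaction type is the intermolecular Ni-catalysed electroreductive or Zn-mediated coupling of aryl/alkenyl (pseudo)halides with allylic acetates, not yet shown on such an enol triflate or for carbocyclic macrocyclisation.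

**Step 7**
Reactants: 8
Product: 9, colleterpenol, (2S,5E)-6,10-dimethyl-2-[(1R,3E,7E,11E)-4,8,12-trimethylcyclotetradeca-3,7,11-trien-1-yl]undeca-5,9-dien-2-ol
Conditions: [Rh(nbd)(dppb)]BF4 (10 mol %), H2 (60 bar), CH2Cl2, rt
Reagents that add atoms: none
Why: In this hydroxyl-directed homogeneous hydrogenation (Brown–Evans type) the cationic Rh chelates the tertiary OH and the adjacent C1=C14 olefin while isolated trisubstituted olefins are essentially inert, and in the chelate the C15 methyl takes the in-plane site next to ring C2 (least A1,2 strain) with the homogeranyl chain on the far face, so H2 arrives syn to OH and gives (1R) under control of the purchased (15S) centre (moderate to good dr expected, with the epimer removable on AgNO3–silica).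

**Compound list**
1 | (3S,6E)-nerolidol | CC(C)=CCC/C(C)=C/CC[C@](C)(O)C=C | starting material
2 | (2E,6E)-farnesyl acetate | CC(C)=CCC/C(C)=C/CC/C(C)=C/COC(C)=O | starting material
3 | (3S,6E)-3-hydroxy-3,7,11-trimethyldodeca-6,10-dien-2-one | CC(C)=CCC/C(C)=C/CC[C@](C)(O)C(C)=O | intermediate
4 | 12-hydroxyfarnesyl acetate (all-E) | OC/C(C)=C/CC/C(C)=C/CC/C(C)=C/COC(C)=O | intermediate
5 | 12-bromofarnesyl acetate (all-E) | BrC/C(C)=C/CC/C(C)=C/CC/C(C)=C/COC(C)=O | intermediate
6 | acyclic C30 α-hydroxy ketone acetate | CC(C)=CCC/C(C)=C/CC[C@](C)(O)C(=O)CC/C(C)=C/CC/C(C)=C/CC/C(C)=C/COC(C)=O | intermediate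
7 | (13Z)-enol triflate of 6 | CC(C)=CCC/C(C)=C/CC[C@](C)(O)/C(OS(=O)(=O)C(F)(F)F)=C/C/C(C)=C/CC/C(C)=C/CC/C(C)=C/COC(C)=O | intermediate
8 | 1,14-didehydrocolleterpenol (macrocyclic tetraene) | CC(C)=CCC/C(C)=C/CC[C@](C)(O)/C1=C/C/C(C)=C/CC/C(C)=C/CC/C(C)=C/C1 | intermediate
9 | colleterpenol | CC(C)=CCC/C(C)=C/CC[C@](C)(O)[C@H]1C/C=C(\C)CC/C=C(\C)CC/C=C(\C)CC1 | target

**Total steps:** 7. **Longest linear sequence:** 6 (2 → 4 → 5 → 6 → 7 → 8 → 9).

**Steps most likely to fail**
1. **Step 6 (proposed new step).**
   - Risks: oligomerisation, protodetriflation, allyl homocoupling, and 5-exo carbonickelation of the alkenyl–Ni onto the side-chain C=C.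
   - Fallback (known chemistry): convert 7 to the alkenylstannane (Pd(0), Me6Sn2). Then close the same C1–C2 bond by an intramolecular Pd-catalysed sp2–sp3 Stille coupling of the alkenylstannane with the allylic acetate, an established macrocyclisation tactic.
2. **Step 7.**
   - Risks: a sluggish reaction at the hindered olefin, over-reduction or isomerisation of the skipped diene, and only modest Me-versus-chain facial discrimination.
   - Fallback: tether the hydride. Form the O–SiMe2H ether with (HMe2Si)2NH and run a Pt-catalysed intramolecular hydrosilylation, which puts H on C1 syn to O and Si on C14. Then protodesilylate the oxasilolane (KOt-Bu/DMSO or TBAF/DMF). The net result is a directed, chemoselective reduction.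
3. **Step 5.**
   - Risks: a free tertiary OH and an acetate are both exposed to 2 equiv of strong base, and the enolate geometry may not be clean.
   - Fallback: reverse the bond order.
     - Triflate ketone 3 itself to CH2=C(OTf)–, which carries no ester and has no E/Z issue, and couple it intermolecularly with the allylic acetate of 4 to make C1–C2.
     - Set C1 by silicon-tethered hydrosilylation/Tamao oxidation of the resulting 1,1-disubstituted olefin.
     - Close the ring at C13–C14 by classical intramolecular alkylation (C14 iodide with a C13 allylic sulfone anion), followed by reductive desulfonylation.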